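**Plan**

- Retrosynthetic cuts: first the four O-benzyl bonds, then O1–C2 and O1''–C2'' of the two pyranone rings (a double retro-oxa-Michael opening), then the C3–C3'' bond (Stille coupling), and in each half the bond between the ketone carbon C4 and the alkyne carbon that becomes C3 (aldehyde plus acetylide).
- Enabling feature: C3 and C3'' are the α-carbons of the aryl ketones C4=O and C4''=O and are bonded to each other, while C2 and C2'' are benzylic and carry O1 and O1''. Opening both rings C therefore erases all four stereocentres and leaves one achiral, unsymmetrical (Z,Z)-2,3-diaroyl-1,4-diarylbuta-1,3-diene that already holds rings A and B of both halves.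
- Forward order: the four benzene rings are bought. Each half is built as an aryl ynone and turned by syn hydrostannation into an α-iodo or α-stannyl enone. The halves are joined at C3–C3'', the two ortho-phenols are unmasked, both rings C are closed in one catalytic operation, and hydrogenolysis ends the route.
- Stereochemistry: the catalyst sets C2 and C2'' (both R) by face selection. C3 and C3'' (both S) follow by protonation and equilibration trans to their own aryl group, which fixes the like relation across C3–C3''.

Key step: step 15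

Remark on the chemistry: the quinine-derived thiourea is assumed to give the 2R sense; this is to be checked on a monomeric α-substituted 2'-hydroxychalcone, and the quinidine-derived pseudoenantiomer takes its place if the model shows 2S.
Remark on the chemistry: the two ring closures of the key step may occur in either order; the intermediate drawn is closed first on the methylated half, and the other order leads to the same product.

**Route**

Step 1
Reactants: 1 5-methoxyresorcinol
Product: 2 1-methoxy-3,5-bis(methoxymethoxy)benzene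
Conditions: MOMCl (2.5 equiv), iPr2NEt, CH2Cl2, 0 °C to rt
Reagents that add atoms: chloromethyl methyl ether (MOMCl), COCCl
Why: Double O-alkylation of the two phenols by the reactive α-chloro ether under mild amine base (Williamson-type acetal ether formation).

Step 2
Reactants: 2 1-methoxy-3,5-bis(methoxymethoxy)benzene
Product: 4 4-methoxy-2,6-bis(methoxymethoxy)benzaldehyde, via aryllithium 3 (not isolated)
Conditions: n-BuLi, TMEDA, THF, 0 °C; then DMF, 0 °C to rt; H2O
Reagents that add atoms: N,N-dimethylformamide, CN(C)C=O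
Why: Directed ortho-metalation at the C–H flanked by the two OCH2OCH3 groups, which cooperate and outrank the methoxy group as directors, followed by formylation of the aryllithium with DMF.

Step 3
Reactants: 4 4-methoxy-2,6-bis(methoxymethoxy)benzaldehyde
Product: 5 2-hydroxy-4-methoxy-6-(methoxymethoxy)benzaldehyde
Conditions: HCl (ca. 1 M in MeOH, about 1 equiv), rt, stopped at the mono-phenol
Reagents that add atoms: none
Why: Acid-catalysed acetal methanolysis in which the MOM group ortho to the aldehyde is cleaved with help of the carbonyl oxygen; the freed phenol then ties up that oxygen in a six-membered hydrogen bond, so the second cleavage should be slower and the reaction can be halted at the mono stage.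

Step 4
Reactants: 5 2-hydroxy-4-methoxy-6-(methoxymethoxy)benzaldehyde
Product: 6 2-benzyloxy-4-methoxy-6-(methoxymethoxy)benzaldehyde
Conditions: BnBr, K2CO3, DMF, 60 °C
Reagents that add atoms: benzyl bromide, BrCc1ccccc1
Why: Williamson ether synthesis; warm carbonate in DMF is enough to alkylate the hydrogen-bonded phenol while aldehyde, MOM and methyl ethers are inert.

Step 5
Reactants: 6 2-benzyloxy-4-methoxy-6-(methoxymethoxy)benzaldehyde; 7 4-ethynylanisole
Product: 9 racemic 1-[2-benzyloxy-4-methoxy-6-(methoxymethoxy)phenyl]-3-(4-methoxyphenyl)prop-2-yn-1-ol, via lithium acetylide 8 (not isolated)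
Conditions: 7, n-BuLi, THF, −78 °C; then 6, −78 to 0 °C; H2O
Reagents that add atoms: none
Why: 1,2-Addition of a lithium acetylide to the aldehyde; the carbinol centre forms as a racemate and is removed in the next step.

Step 6
Reactants: 9 racemic propargylic alcohol of the methylated half
Product: 10 1-[2-benzyloxy-4-methoxy-6-(methoxymethoxy)phenyl]-3-(4-methoxyphenyl)prop-2-yn-1-one
Conditions: activated MnO2 (excess), CH2Cl2, rt
Reagents that add atoms: none
Why: MnO2 oxidation of a doubly activated (benzylic and propargylic) alcohol to the ynone under neutral conditions that leave MOM and benzyl ethers untouched.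

Step 7
Reactants: 10 ynone of the methylated half
Product: 12 (E)-1-[2-benzyloxy-4-methoxy-6-(methoxymethoxy)phenyl]-2-iodo-3-(4-methoxyphenyl)prop-2-en-1-one (aroyl and anisyl cis), via α-tributylstannyl enone 11 (not isolated)
Conditions: Bu3SnH (1.1 equiv, slow addition), Pd(PPh3)4 (2 mol%, zerovalent palladium), THF, 0 °C; then I2, 0 °C, dark
Reagents that add atoms: iodine, I-I
Why: Palladium-catalysed syn hydrostannation of an ynone delivers hydrogen to the β-carbon and tin to the α-carbon (H and Sn cis), and iododestannylation of the alkenylstannane proceeds with retention of the alkene geometry.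

Step 8
Reactants: 13 2,4,6-trihydroxybenzaldehyde
Product: 14 2,4-bis(benzyloxy)-6-hydroxybenzaldehyde
Conditions: BnBr (2.1 equiv), K2CO3, DMF, rt
Reagents that add atoms: benzyl bromide, BrCc1ccccc1
Why: Williamson benzylation of the 4-OH and one 2-OH; the last hydroxyl is then locked in the hydrogen bond to the aldehyde and is left free under mild carbonate conditions.

Step 9
Reactants: 14 2,4-bis(benzyloxy)-6-hydroxybenzaldehyde
Product: 15 2,4-bis(benzyloxy)-6-(methoxymethoxy)benzaldehyde
Conditions: NaH, THF–DMF, 0 °C; then MOMCl, 0 °C to rt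
Reagents that add atoms: chloromethyl methyl ether (MOMCl), COCCl
Why: Deprotonation of the chelated phenol with NaH and O-alkylation with MOMCl (acetal ether formation) gives the acid-labile mask of the future ring oxygen O1''.

Step 10
Reactants: 15 2,4-bis(benzyloxy)-6-(methoxymethoxy)benzaldehyde; 16 1-benzyloxy-4-ethynylbenzene
Product: 18 racemic 1-[2,4-bis(benzyloxy)-6-(methoxymethoxy)phenyl]-3-[4-(benzyloxy)phenyl]prop-2-yn-1-ol, via lithium acetylide 17 (not isolated)
Conditions: 16, n-BuLi, THF, −78 °C; then 15, −78 to 0 °C; H2O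
Reagents that add atoms: none
Why: 1,2-Addition of a lithium acetylide to the aldehyde; the racemic carbinol centre is removed in the next step.

Step 11
Reactants: 18 racemic propargylic alcohol of the free-phenol half
Product: 19 1-[2,4-bis(benzyloxy)-6-(methoxymethoxy)phenyl]-3-[4-(benzyloxy)phenyl]prop-2-yn-1-one
Conditions: activated MnO2 (excess), CH2Cl2, rt
Reagents that add atoms: none
Why: MnO2 oxidation of a benzylic and propargylic alcohol to the ynone under neutral conditions.

Step 12
Reactants: 19 ynone of the free-phenol half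
Product: 20 (E)-1-[2,4-bis(benzyloxy)-6-(methoxymethoxy)phenyl]-3-[4-(benzyloxy)phenyl]-2-(tributylstannyl)prop-2-en-1-one (aroyl and aryl cis)
Conditions: Bu3SnH (1.1 equiv, slow addition), Pd(PPh3)4 (2 mol%), THF, 0 °C; chromatography on Et3N-deactivated silica
Reagents that add atoms: tributyltin hydride, CCCC[SnH](CCCC)CCCC
Why: Palladium-catalysed syn hydrostannation of the ynone, with hydride delivered to the β-carbon polarised by the ketone and tin placed on the α-carbon, so that H and Sn end up cis.

Step 13
Reactants: 12 α-iodo enone of the methylated half; 20 α-stannyl enone of the free-phenol half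
Product: 21 (2Z,3Z)-1-[2-benzyloxy-4-methoxy-6-(methoxymethoxy)phenyl]-4-[2,4-bis(benzyloxy)-6-(methoxymethoxy)phenyl]-2-(4-methoxybenzylidene)-3-[4-(benzyloxy)benzylidene]butane-1,4-dione
Conditions: Pd(PPh3)4 (10 mol%), Cu(O2CC4H3S) (CuTC, monovalent copper, 1.5 equiv), DMF, rt, dark
Reagents that add atoms: none
Why: Stille cross-coupling of an alkenyl iodide with an alkenylstannane forms C3–C3'' with retention at both alkenes; CuTC speeds the tin-to-copper transmetalation that is otherwise slow for a hindered, electron-poor α-stannyl enone, and the neutral room-temperature conditions spare MOM and benzyl ethers.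

Step 14
Reactants: 21 fully protected bichalcone
Product: 22 (2Z,3Z)-1-(2-benzyloxy-6-hydroxy-4-methoxyphenyl)-4-[2,4-bis(benzyloxy)-6-hydroxyphenyl]-2-(4-methoxybenzylidene)-3-[4-(benzyloxy)benzylidene]butane-1,4-dione
Conditions: HCl (ca. 1 M in MeOH–THF), rt
Reagents that add atoms: none
Why: Acid-catalysed methanolysis of the two aryl MOM acetals; benzyl and methyl ethers are stable, and dilute acid at room temperature should be too mild to cyclise or isomerise the 6'-benzyloxy-2'-hydroxy enones at a useful rate.

Step 15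
Reactants: 22 bis(2'-hydroxy) bichalcone
Product: 24 (2R,3S,2''R,3''S)-5,5'',7'',4'''-tetrakis(benzyloxy)-7,4'-dimethoxy-3,3''-biflavanone, via mono-flavanone 23 (not isolated)
Conditions: 9-amino-9-deoxy-epi-quinine-derived 3,5-bis(trifluoromethyl)phenyl thiourea (20 mol%), toluene, 0 °C to rt
Reagents that add atoms: none
Why: Proposed new method: the quinuclidine nitrogen of the bifunctional thiourea acts as a general base on each hydrogen-bonded 2'-phenol while the thiourea N–H pair binds the adjacent ketone, so that the phenol oxygen adds to the β-carbon of its own enone (forming O1–C2 and O1''–C2'') and the enol so formed is protonated at C3 or C3''; the closest known reaction type is the cinchona-thiourea-catalysed enantioselective intramolecular oxa-Michael cyclisation of 2'-hydroxychalcones, including α-substituted ones that give trans-3-substituted flavanones, which has not been run twice on one cross-conjugated bis-enone. Both pyranone rings (ring C of each half) close in the 6-endo-trig mode, one after the other through mono-flavanone 23. C2 and C2'' (both R) are set by the catalyst, which must pick the same enantioface of each trisubstituted alkene, whose (Z) geometry stems from the syn hydrostannations; C3 and C3'' (both S) are set by protonation and amine-mediated equilibration of these epimerisable α-keto carbons to the 2,3-trans arrangement, so each is governed by its own C2 and the like relation across C3–C3'' follows. The step needs catalyst control to override the bias of the first-formed flavanone in the second closure, which is helped by the twist about the C3–C3'' bond that decouples the two enones and by the fact that each phenol can reach only its own β-carbon in a six-membered closure. It also needs the uncatalysed cyclisation and the retro-Michael opening to stay slow, which the benzyl ethers on the second ortho oxygen of each ring A secure, and it needs the mono-cyclised dienol not to be protonated at the γ-carbon to a C3=C3'' alkylidene, for which the non-ionic hydrogen-bonding conditions in toluene are chosen. Mismatched closures should end mostly in the separable unlike diastereomer, which should raise the enantiomeric purity of 24.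

Step 16
Reactants: 24 tetra-O-benzyl biflavanone
Product: 25 (2R,3S,2''R,3''S)-5,5'',7'',4'''-tetrahydroxy-7,4'-dimethoxy-3,3''-biflavanone (CNP0279849.2)
Conditions: H2 (1 atm), 10% Pd/C, EtOAc–MeOH, rt, stopped after uptake of 4 equiv
Reagents that add atoms: none
Why: Catalytic hydrogenolysis of the four aryl benzyl ethers under neutral conditions; the flavanone C2–O1 bonds, though benzylic, are secondary and hindered and should cleave much more slowly, and without base neither C3 epimerises nor ring C opens, so the four stereocentres are carried through unchanged.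

**Compound list**

1 | 5-methoxyresorcinol | COc1cc(O)cc(O)c1 | starting material
2 | 1-methoxy-3,5-bis(methoxymethoxy)benzene | COCOc1cc(OC)cc(OCOC)c1 | intermediate
3 | [4-methoxy-2,6-bis(methoxymethoxy)phenyl]lithium | [Li]c1c(OCOC)cc(OC)cc1OCOC | intermediate (not isolated)
4 | 4-methoxy-2,6-bis(methoxymethoxy)benzaldehyde | O=Cc1c(OCOC)cc(OC)cc1OCOC | intermediate
5 | 2-hydroxy-4-methoxy-6-(methoxymethoxy)benzaldehyde | O=Cc1c(O)cc(OC)cc1OCOC | intermediate
6 | 2-benzyloxy-4-methoxy-6-(methoxymethoxy)benzaldehyde | O=Cc1c(OCOC)cc(OC)cc1OCc1ccccc1 | intermediate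
7 | 4-ethynylanisole | C#Cc1ccc(OC)cc1 | starting material
8 | lithium (4-methoxyphenyl)acetylide | [Li]C#Cc1ccc(OC)cc1 | intermediate (not isolated)
9 | racemic 1-[2-benzyloxy-4-methoxy-6-(methoxymethoxy)phenyl]-3-(4-methoxyphenyl)prop-2-yn-1-ol | OC(C#Cc1ccc(OC)cc1)c1c(OCOC)cc(OC)cc1OCc1ccccc1 | intermediate
10 | 1-[2-benzyloxy-4-methoxy-6-(methoxymethoxy)phenyl]-3-(4-methoxyphenyl)prop-2-yn-1-one | O=C(C#Cc1ccc(OC)cc1)c1c(OCOC)cc(OC)cc1OCc1ccccc1 | intermediate
11 | (E)-1-[2-benzyloxy-4-methoxy-6-(methoxymethoxy)phenyl]-3-(4-methoxyphenyl)-2-(tributylstannyl)prop-2-en-1-one | O=C(c1c(OCOC)cc(OC)cc1OCc1ccccc1)/C(=C\c1ccc(OC)cc1)[Sn](CCCC)(CCCC)CCCC | intermediate (not isolated)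
12 | (E)-1-[2-benzyloxy-4-methoxy-6-(methoxymethoxy)phenyl]-2-iodo-3-(4-methoxyphenyl)prop-2-en-1-one | O=C(c1c(OCOC)cc(OC)cc1OCc1ccccc1)/C(I)=C\c1ccc(OC)cc1 | intermediate
13 | 2,4,6-trihydroxybenzaldehyde | O=Cc1c(O)cc(O)cc1O | starting material
14 | 2,4-bis(benzyloxy)-6-hydroxybenzaldehyde | O=Cc1c(O)cc(OCc2ccccc2)cc1OCc1ccccc1 | intermediate
15 | 2,4-bis(benzyloxy)-6-(methoxymethoxy)benzaldehyde | O=Cc1c(OCOC)cc(OCc2ccccc2)cc1OCc1ccccc1 | intermediate
16 | 1-benzyloxy-4-ethynylbenzene | C#Cc1ccc(OCc2ccccc2)cc1 | starting material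
17 | lithium [4-(benzyloxy)phenyl]acetylide | [Li]C#Cc1ccc(OCc2ccccc2)cc1 | intermediate (not isolated)
18 | racemic 1-[2,4-bis(benzyloxy)-6-(methoxymethoxy)phenyl]-3-[4-(benzyloxy)phenyl]prop-2-yn-1-ol | OC(C#Cc1ccc(OCc2ccccc2)cc1)c1c(OCOC)cc(OCc2ccccc2)cc1OCc1ccccc1 | intermediate
19 | 1-[2,4-bis(benzyloxy)-6-(methoxymethoxy)phenyl]-3-[4-(benzyloxy)phenyl]prop-2-yn-1-one | O=C(C#Cc1ccc(OCc2ccccc2)cc1)c1c(OCOC)cc(OCc2ccccc2)cc1OCc1ccccc1 | intermediate
20 | (E)-1-[2,4-bis(benzyloxy)-6-(methoxymethoxy)phenyl]-3-[4-(benzyloxy)phenyl]-2-(tributylstannyl)prop-2-en-1-one | O=C(c1c(OCOC)cc(OCc2ccccc2)cc1OCc1ccccc1)/C(=C\c1ccc(OCc2ccccc2)cc1)[Sn](CCCC)(CCCC)CCCC | intermediate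
21 | (2Z,3Z)-1-[2-benzyloxy-4-methoxy-6-(methoxymethoxy)phenyl]-4-[2,4-bis(benzyloxy)-6-(methoxymethoxy)phenyl]-2-(4-methoxybenzylidene)-3-[4-(benzyloxy)benzylidene]butane-1,4-dione | COc1ccc(cc1)\C=C(/C(=O)c1c(OCOC)cc(OC)cc1OCc1ccccc1)C(/C(=O)c1c(OCOC)cc(OCc2ccccc2)cc1OCc1ccccc1)=C/c1ccc(OCc2ccccc2)cc1 | intermediate
22 | (2Z,3Z)-1-(2-benzyloxy-6-hydroxy-4-methoxyphenyl)-4-[2,4-bis(benzyloxy)-6-hydroxyphenyl]-2-(4-methoxybenzylidene)-3-[4-(benzyloxy)benzylidene]butane-1,4-dione | COc1ccc(cc1)\C=C(/C(=O)c1c(O)cc(OC)cc1OCc1ccccc1)C(/C(=O)c1c(O)cc(OCc2ccccc2)cc1OCc1ccccc1)=C/c1ccc(OCc2ccccc2)cc1 | intermediate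
23 | (2R,3S)-5-benzyloxy-7-methoxy-2-(4-methoxyphenyl)-3-{(Z)-1-[2,4-bis(benzyloxy)-6-hydroxybenzoyl]-2-[4-(benzyloxy)phenyl]vinyl}chroman-4-one | COc1ccc([C@@H]2Oc3cc(OC)cc(OCc4ccccc4)c3C(=O)[C@H]2C(/C(=O)c2c(O)cc(OCc3ccccc3)cc2OCc2ccccc2)=C/c2ccc(OCc3ccccc3)cc2)cc1 | intermediate (not isolated)
24 | (2R,3S,2''R,3''S)-5,5'',7'',4'''-tetrakis(benzyloxy)-7,4'-dimethoxy-3,3''-biflavanone | COc1ccc([C@@H]2Oc3cc(OC)cc(OCc4ccccc4)c3C(=O)[C@H]2[C@@H]2C(=O)c3c(OCc4ccccc4)cc(OCc4ccccc4)cc3O[C@H]2c2ccc(OCc3ccccc3)cc2)cc1 | intermediate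
25 | (2R,3S,2''R,3''S)-5,5'',7'',4'''-tetrahydroxy-7,4'-dimethoxy-3,3''-biflavanone (CNP0279849.2) | COc1ccc([C@@H]2Oc3cc(OC)cc(O)c3C(=O)[C@H]2[C@@H]2C(=O)c3c(O)cc(O)cc3O[C@H]2c2ccc(O)cc2)cc1 | target

**Count and risks**

Total step count: 16. Longest linear sequence: 11 steps (steps 1 to 7, then 13 to 16, from 5-methoxyresorcinol).

Steps most likely to fail:

1. Step 15. The catalyst may not override the bias of the first-formed stereocentres in the second closure, the hindered α-substituted enones may close slowly, and γ-protonation of the mono-cyclised dienol may compete. Fallback by known chemistry, setting out from 22: heating with NaOAc in EtOH (the classical thermodynamic chalcone-to-flavanone isomerisation) should close both rings without enantiocontrol and equilibrate C3 and C3'' to trans. This should give the racemic like (2R*,3S*,2''R*,3''S*) tetra-O-benzyl biflavanone F1 beside the racemic unlike (2R*,3S*,2''S*,3''R*) tetra-O-benzyl biflavanone F2. F2 is removed on silica, and F1 is resolved by preparative HPLC on a chiral stationary phase (amylose tris(3,5-dimethylphenylcarbamate)). The (2R,3S,2''R,3''S) enantiomer returns to the route at 24, its configuration to be assigned by ECD or X-ray analysis.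

2. Step 13. Transmetalation of the hindered, electron-poor α-stannyl enone may be too slow, so that protodestannylation and homocoupling take over. Fallback, setting out from 20: reduction of the ketone with iBu2AlH (CH2Cl2, −78 °C) should give the racemic α-stannyl allylic alcohol F3, a more electron-rich and less encumbered alkenylstannane. Stille coupling of F3 with 12 [Pd(PPh3)4, Cu(O2CC4H3S), DMF, rt] should give the racemic dienyl alcohol F4. MnO2 oxidation of this benzylic and allylic carbinol (CH2Cl2, rt) restores the ketone and returns to the route at 21.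

3. Step 3. The acetal cleavage may fail to stop at one MOM group, with over-cleavage to the diol or incomplete conversion. Fallback, setting out from 4: both MOM groups are removed on purpose (HCl, MeOH, 50 °C) to give 2,6-dihydroxy-4-methoxybenzaldehyde F5. Mono-benzylation (BnBr, 1.0 equiv, K2CO3, acetone, reflux) should stop after one alkylation, because the remaining hydroxyl is held by the hydrogen bond to the aldehyde, and give 2-benzyloxy-6-hydroxy-4-methoxybenzaldehyde F6. MOM ether formation (NaH, MOMCl, THF–DMF, 0 °C) then returns to the route at 6, bypassing 5.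

Further compounds
F1 | step 15 | racemic like (2R*,3S*,2''R*,3''S*)-5,5'',7'',4'''-tetrakis(benzyloxy)-7,4'-dimethoxy-3,3''-biflavanone (both enantiomers) | COc1ccc([C@@H]2Oc3cc(OC)cc(OCc4ccccc4)c3C(=O)[C@H]2[C@@H]2C(=O)c3c(OCc4ccccc4)cc(OCc4ccccc4)cc3O[C@H]2c2ccc(OCc3ccccc3)cc2)cc1.COc1ccc([C@H]2Oc3cc(OC)cc(OCc4ccccc4)c3C(=O)[C@@H]2[C@H]2C(=O)c3c(OCc4ccccc4)cc(OCc4ccccc4)cc3O[C@@H]2c2ccc(OCc3ccccc3)cc2)cc1
F2 | step 15 | racemic unlike (2R*,3S*,2''S*,3''R*)-5,5'',7'',4'''-tetrakis(benzyloxy)-7,4'-dimethoxy-3,3''-biflavanone (both enantiomers) | COc1ccc([C@@H]2Oc3cc(OC)cc(OCc4ccccc4)c3C(=O)[C@H]2[C@H]2C(=O)c3c(OCc4ccccc4)cc(OCc4ccccc4)cc3O[C@@H]2c2ccc(OCc3ccccc3)cc2)cc1.COc1ccc([C@H]2Oc3cc(OC)cc(OCc4ccccc4)c3C(=O)[C@@H]2[C@@H]2C(=O)c3c(OCc4ccccc4)cc(OCc4ccccc4)cc3O[C@H]2c2ccc(OCc3ccccc3)cc2)cc1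
F3 | step 13 | racemic (E)-1-[2,4-bis(benzyloxy)-6-(methoxymethoxy)phenyl]-3-[4-(benzyloxy)phenyl]-2-(tributylstannyl)prop-2-en-1-ol | OC(c1c(OCOC)cc(OCc2ccccc2)cc1OCc1ccccc1)/C(=C\c1ccc(OCc2ccccc2)cc1)[Sn](CCCC)(CCCC)CCCC
F4 | step 13 | racemic (2Z,3Z)-1-[2-benzyloxy-4-methoxy-6-(methoxymethoxy)phenyl]-4-[2,4-bis(benzyloxy)-6-(methoxymethoxy)phenyl]-4-hydroxy-2-(4-methoxybenzylidene)-3-[4-(benzyloxy)benzylidene]butan-1-one | COc1ccc(cc1)\C=C(/C(=O)c1c(OCOC)cc(OC)cc1OCc1ccccc1)C(/C(O)c1c(OCOC)cc(OCc2ccccc2)cc1OCc1ccccc1)=C/c1ccc(OCc2ccccc2)cc1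
F5 | step 3 | 2,6-dihydroxy-4-methoxybenzaldehyde | O=Cc1c(O)cc(OC)cc1O
F6 | step 3 | 2-benzyloxy-6-hydroxy-4-methoxybenzaldehyde | O=Cc1c(O)cc(OC)cc1OCc1ccccc1
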